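**Plan**
Cuts: (a) O1–C2 of furanone ring B, which opens the hemiketal to an ortho-hydroxyaryl 1,2-diketone. (b) One carbonyl carbon is put back between O1 and C2, giving the six-membered lactone of 3-farnesyl-4,7-dihydroxycoumarin (ammoresinol). (c) C3–C1' of that coumarin is cut, giving 4,7-dihydroxycoumarin and (2E,6E)-farnesol.
Enabling feature: in ring B the hemiketal carbon C2 lies between O1 and the ketone C3 on resorcinol ring A. Ring B is therefore a masked aryl 1,2-diketone, and target = ammoresinol + O2 − CO2, atom for atom.
Forward order: ring A and a temporary pyranone ring are bought together. The chain is joined at the acidic C3 by palladium-catalysed allylation, and ring B arises last by an oxidative six-to-five ring contraction.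
Helper: the lactone carbonyl makes C3 an enolate carbon for both the allylation and the O2 capture. It also masks O1, and it leaves as CO2 within the key step itself.
Stereochemistry: both E alkenes come from farnesol. The only stereocentre, C2 (R), is set in the last step, when a β-diketone-cleaving dioxygenase closes O1 onto the Re face of the nascent C2 ketone.

Key step: step 3

Assumption: the hemiketal carbon of the target is taken to reopen to the achiral open diketone only slowly without base, so one enantiomer can be isolated and kept cold at or below pH 6.5.

Step 1
Reactants: 1 (2E,6E)-farnesol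
Product: 2 (2E,6E)-farnesyl methyl carbonate
Conditions: ClCO2Me, pyridine, CH2Cl2, 0 °C to rt
Reagents that add atoms: methyl chloroformate, COC(=O)Cl
Why: O-acylation of a primary allylic alcohol with a chloroformate under pyridine buffering should leave the alkenes and their E geometry untouched and installs a leaving group that later supplies its own base.

Step 2
Reactants: 2 (2E,6E)-farnesyl methyl carbonate; 3 4,7-dihydroxycoumarin
Product: 4 ammoresinol (3-[(2E,6E)-farnesyl]-4,7-dihydroxycoumarin)
Conditions: Pd(PPh3)4 (5 mol %), 3 in excess, THF–DMF, 40 °C, argon
Reagents that add atoms: none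
Why: Tsuji–Trost allylic alkylation, in which zerovalent palladium ionises 2 with loss of CO2, the released methoxide deprotonates only the strongly acidic 4-OH of 3, and the soft enolate attacks the unhindered CH2 terminus of the π-allyl complex through C3; any 4-O-allyl ether is re-ionised and funnelled to the C-allyl product, the 7-OH stays protonated, excess 3 suppresses double allylation, and the E geometry should hold because syn–anti exchange would need a tertiary σ-palladium species.

Step 3
Reactants: 4 ammoresinol
Product: 9 (R)-2-[(2E,6E)-farnesyl]-2,6-dihydroxybenzofuran-3(2H)-one (target), via C3 hydroperoxide 5 (not isolated), via fused dioxetane 6 (not isolated), via aryl hydrogen carbonate 7 (not isolated), via open 1,2-diketone 8 (not isolated)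
Conditions: engineered β-diketone dioxygenase (cupin fold, acetylacetone-cleaving Dke1 class, EC 1.13.11.50, loaded with FeSO4), air, MES buffer pH 6.2, 2-hydroxypropyl-β-cyclodextrin, 5% DMSO, 15 °C, MTBE overlay; cold base-free extraction
Reagents that add atoms: dioxygen, O=O
Why: Proposed new method: the enolate of 4 chelates through O4 and the lactone carbonyl oxygen to the divalent iron held by the three-histidine site, its carbon C3 captures triplet O2 to give peroxidate 5, the distal oxygen adds to the lactone carbonyl C2 to give dioxetane 6, and cleavage of O–O and C2–C3 gives the carbonic half ester 7, which loses CO2 and so uncovers the phenol O1 of diketone 8. The closest known reaction type is the cleavage of acetylacetone and other β-dicarbonyl compounds into a 1,2-dicarbonyl compound and a carboxylic acid by this enzyme class, mirrored in the flask by the copper-catalysed aerobic deacylation of 2-substituted acetoacetates; new are the 4-hydroxycoumarin substrate, in which the acid fragment is carbonic acid and departs as gas, and the stereoselective closure that follows. Ring B closes by 5-exo-trig addition of O1 to the C2 ketone of 8, so that the six-membered lactone contracts to the five-membered hemiketal. The new stereocentre C2 is controlled by the protein: O1 can reach C2 only when the O=C–C=O unit is twisted by about 90°, the two twisted forms are mirror images, and a pocket that keeps the aryl ketone on the metal and the farnesyl chain in a lipophilic tunnel should admit only the form that presents the Re face, which gives (R); variants are screened for this sense. Chemoselectivity over the three trisubstituted alkenes and ring A is secured because only the metal-bound enolate carbon reacts with ground-state O2 and no peracid, singlet oxygen or oxo-iron species is formed, and regioselectivity for C2 over C4 is secured because C4 is deactivated as a vinylogous carbonate by O1 and the 7-OH whereas C2 is an aryl ester carbonyl, this enzyme class being known to cut beside the more electrophilic carbonyl group. Mildly acidic buffer, low temperature and continuous extraction into MTBE should keep the released hemiketal from reopening.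

**Compound list**
1 | (2E,6E)-farnesol | CC(C)=CCC/C(C)=C/CC/C(C)=C/CO | starting material
2 | (2E,6E)-farnesyl methyl carbonate | CC(C)=CCC/C(C)=C/CC/C(C)=C/COC(=O)OC | intermediate
3 | 4,7-dihydroxycoumarin | O=c1cc(O)c2ccc(O)cc2o1 | starting material
4 | ammoresinol, 3-[(2E,6E)-farnesyl]-4,7-dihydroxycoumarin | CC(C)=CCC/C(C)=C/CC/C(C)=C/Cc1c(O)c2ccc(O)cc2oc1=O | intermediate
5 | 3-[(2E,6E)-farnesyl]-3-hydroperoxy-7-hydroxychromane-2,4-dione (enzyme-bound, not isolated; C3 configuration without consequence) | CC(C)=CCC/C(C)=C/CC/C(C)=C/CC1(OO)C(=O)Oc2cc(O)ccc2C1=O | intermediate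
6 | 3-[(2E,6E)-farnesyl]-2,7-dihydroxy-2,3-epidioxychroman-4-one, dioxetane fused across C2–C3 (not isolated) | CC(C)=CCC/C(C)=C/CC/C(C)=C/CC12OOC1(O)Oc1cc(O)ccc1C2=O | intermediate
7 | 5-hydroxy-2-[(4E,8E)-5,9,13-trimethyl-2-oxotetradeca-4,8,12-trienoyl]phenyl hydrogen carbonate (not isolated) | CC(C)=CCC/C(C)=C/CC/C(C)=C/CC(=O)C(=O)c1ccc(O)cc1OC(=O)O | intermediate
8 | (4E,8E)-1-(2,4-dihydroxyphenyl)-5,9,13-trimethyltetradeca-4,8,12-triene-1,2-dione (not isolated) | CC(C)=CCC/C(C)=C/CC/C(C)=C/CC(=O)C(=O)c1ccc(O)cc1O | intermediate
9 | (2R)-2,6-dihydroxy-2-[(2E,6E)-3,7,11-trimethyldodeca-2,6,10-trien-1-yl]-1-benzofuran-3(2H)-one | CC(C)=CCC/C(C)=C/CC/C(C)=C/C[C@@]1(O)Oc2cc(O)ccc2C1=O | target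

Total step count: 3
Longest linear sequence: 3 (1 → 2 → 4 → 9)

**Steps most likely to fail**

Step 3.
- What may go wrong: low turnover of a bulky lipophilic substrate by a pocket evolved for small diketones; attack of the peroxidate at the wrong carbonyl group; ring closure after release from the protein, with loss of facial selectivity.
- Further risks: enolisation of the doubly activated CH2 of the open form, and racemisation by ring opening during isolation.
- Fallback: it uses known chemistry, sets out from 4 and comes back at 9.
- The enolate of 4 is hydroxylated at C3 with 3-phenyl-2-(phenylsulfonyl)oxaziridine (K2CO3, THF, 0 °C). This oxidant leaves isolated alkenes alone and should give racemic 3-farnesyl-3,7-dihydroxychromane-2,4-dione F1.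
- Lactone hydrolysis and decarboxylation of the resulting β-keto acid (aq NaHCO3/THF, then pH 4, 40 °C) should give the racemic ketol (4E,8E)-1-(2,4-dihydroxyphenyl)-2-hydroxy-5,9,13-trimethyltetradeca-4,8,12-trien-1-one F2.
- Oxidation of the ketol with catalytic Cu(OAc)2 and air in MeOH should give diketone 8, which closes by itself to the racemic hemiketal F3.
- Preparative supercritical-fluid chromatography on amylose tris(3,5-dimethylphenylcarbamate) with neutral CO2/iPrOH should separate 9 from the (S)-hemiketal F4. A trace of Et3N re-equilibrates that enantiomer to the racemate for recycling.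

Step 2.
- What may go wrong: double allylation at C3, O-allylation of the 7-OH, attack at the tertiary allyl terminus, erosion of the E geometry by π–σ–π exchange, and β-hydride elimination of the π-allyl complex.
- Fallback: it makes the C3–C1' bond before the lactone ring exists, sets out from 1 and comes back at 4.
- 1 is converted with PBr3 (Et2O, 0 °C) into (2E,6E)-farnesyl bromide F5.
- The trilithium salt of commercial 2,4-dihydroxyacetophenone (LiHMDS, 3.3 equiv, THF, −78 to 0 °C) is alkylated by SN2 at its enolate carbon. This should give (4E,8E)-1-(2,4-dihydroxyphenyl)-5,9,13-trimethyltetradeca-4,8,12-trien-1-one F6.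
- Claisen-type condensation of this ortho-hydroxyaryl ketone with diethyl carbonate (NaH, toluene, 100 °C, acidic work-up) should close the pyranone ring and deliver 4 with the chain at C3 only.

Step 1.
- What may go wrong: ionisation or allylic transposition of the activated ester during preparation or on silica.
- Fallback: it drops the activated ester altogether, sets out from 1 (with 3) and comes back at 4.
- It is a dehydrative allylation with Pd(PPh3)4 and Et3B in THF at 50 °C, in which the borane turns the hydroxyl group into the leaving group. It makes no new compound (F0).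

**Further compounds**
F1 | step 3 | racemic 3-[(2E,6E)-farnesyl]-3,7-dihydroxychromane-2,4-dione | CC(C)=CCC/C(C)=C/CC/C(C)=C/CC1(O)C(=O)Oc2cc(O)ccc2C1=O
F2 | step 3 | racemic (4E,8E)-1-(2,4-dihydroxyphenyl)-2-hydroxy-5,9,13-trimethyltetradeca-4,8,12-trien-1-one | CC(C)=CCC/C(C)=C/CC/C(C)=C/CC(O)C(=O)c1ccc(O)cc1O
F3 | step 3 | racemic 2-[(2E,6E)-farnesyl]-2,6-dihydroxybenzofuran-3(2H)-one | CC(C)=CCC/C(C)=C/CC/C(C)=C/CC1(O)Oc2cc(O)ccc2C1=O
F4 | step 3 | (S)-2-[(2E,6E)-farnesyl]-2,6-dihydroxybenzofuran-3(2H)-one | CC(C)=CCC/C(C)=C/CC/C(C)=C/C[C@]1(O)Oc2cc(O)ccc2C1=O
F5 | step 2 | (2E,6E)-farnesyl bromide | CC(C)=CCC/C(C)=C/CC/C(C)=C/CBr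
F6 | step 2 | (4E,8E)-1-(2,4-dihydroxyphenyl)-5,9,13-trimethyltetradeca-4,8,12-trien-1-one | CC(C)=CCC/C(C)=C/CC/C(C)=C/CCC(=O)c1ccc(O)cc1O
F0 | step 1 | none | none
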